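The chromene benzene ring (C4a, C5, C6, C7, C8, C8a) is built by cycloaddition instead of by substituting a resorcinol. A dimedone-derived 1,3-bis(trimethylsilyloxy)cyclohexadiene adds to an alkynyl ketone and the adduct sheds isobutene. One heating step therefore forms C4a–C8a and C5–C6 and fixes O1 at C8a, the C4 carbon at C4a, the arylethyl chain at C5 and oxygen at C7 without isomers. The feature exploited is the 1,3-dioxygen pattern at C8a and C7 beside the vicinal carbon substituents at C4a and C5. The dienophile is a cross-conjugated enynone: silyl-protected 4-hydroxyphenethyl on the alkyne, 2-methylprop-1-enyl on the carbonyl, which later closes the pyran ring.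

Key step: step 8

Assumption: the aryl triisopropylsilyl ether is taken to survive K2CO3 in methanol at 0 °C to room temperature for the few hours of step 3; a non-protic alternative is given among the fallbacks.

Step 1
Reactants: 1 methyl 3-(4-hydroxyphenyl)propanoate
Product: 2 methyl 3-[4-(triisopropylsilyloxy)phenyl]propanoate
Conditions: TIPSCl, imidazole, DMF, rt
Reagents that add atoms: triisopropylsilyl chloride, CC(C)[Si](Cl)(C(C)C)C(C)C
Why: Standard imidazole-mediated O-silylation of a phenol; the bulky silyl ether is chosen because it should tolerate hydride, organolithium, heat and mild base and be removable by fluoride at the end.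

Step 2
Reactants: 2 methyl 3-[4-(triisopropylsilyloxy)phenyl]propanoate
Product: 3 3-[4-(triisopropylsilyloxy)phenyl]propanal
Conditions: iBu2AlH (1.1 equiv), CH2Cl2, −78 °C; aq. potassium sodium tartrate
Reagents that add atoms: none
Why: Partial reduction of a methyl ester at low temperature, where the tetrahedral aluminium hemiacetal persists until work-up and releases the aldehyde.

Step 3
Reactants: 3 3-[4-(triisopropylsilyloxy)phenyl]propanal; 4 dimethyl (1-diazo-2-oxopropyl)phosphonate (Ohira–Bestmann reagent)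
Product: 5 [4-(but-3-yn-1-yl)phenoxy]triisopropylsilane
Conditions: 4 (1.3 equiv), K2CO3 (2 equiv), MeOH, 0 °C to rt
Reagents that add atoms: dimethyl (1-diazo-2-oxopropyl)phosphonate 4, CC(=O)C(=[N+]=[N-])P(=O)(OC)OC
Why: Seyferth–Gilbert homologation in the Ohira–Bestmann variant: methanolysis of the acetyl group gives the diazomethylphosphonate anion, which olefinates the aldehyde and loses N2 with 1,2-hydrogen shift to the terminal alkyne.

Step 4
Reactants: 5 [4-(but-3-yn-1-yl)phenoxy]triisopropylsilane; 6 3-methylbut-2-enal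
Product: 7 racemic 2-methyl-8-[4-(triisopropylsilyloxy)phenyl]oct-2-en-5-yn-4-ol
Conditions: n-BuLi, THF, −78 °C; then 6, −78 to 0 °C; H2O
Reagents that add atoms: 3-methylbut-2-enal 6, CC(C)=CC=O
Why: 1,2-Addition of a lithium acetylide to an enal; the carbinol centre is formed racemic and is destroyed in the next step.

Step 5
Reactants: 7 racemic 2-methyl-8-[4-(triisopropylsilyloxy)phenyl]oct-2-en-5-yn-4-ol
Product: 8 2-methyl-8-[4-(triisopropylsilyloxy)phenyl]oct-2-en-5-yn-4-one
Conditions: activated MnO2 (excess), CH2Cl2, rt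
Reagents that add atoms: none
Why: The alcohol is both allylic and propargylic, the substrate class for which MnO2 oxidation is selective and mild.

Step 6
Reactants: 9 dimedone (5,5-dimethylcyclohexane-1,3-dione)
Product: 10 5,5-dimethyl-3-(trimethylsilyloxy)cyclohex-2-en-1-one
Conditions: TMSCl, Et3N, Et2O, 0 °C to rt; filter, distil
Reagents that add atoms: chlorotrimethylsilane, C[Si](C)(C)Cl
Why: O-Silylation of the enol form of a cyclic 1,3-diketone to the vinylogous silyl ester.

Step 7
Reactants: 10 5,5-dimethyl-3-(trimethylsilyloxy)cyclohex-2-en-1-one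
Product: 11 5,5-dimethyl-1,3-bis(trimethylsilyloxy)cyclohexa-1,3-diene
Conditions: LiN(iPr)2, THF, −78 °C; TMSCl, −78 °C to rt; non-aqueous work-up, distil
Reagents that add atoms: chlorotrimethylsilane, C[Si](C)(C)Cl
Why: Kinetic enolisation and O-silylation of the dienolate; deprotonation at either ring CH2 leads to the same 1,3-bis(silyloxy)diene, so no regiochemical issue arises.

Step 8
Reactants: 8 2-methyl-8-[4-(triisopropylsilyloxy)phenyl]oct-2-en-5-yn-4-one; 11 5,5-dimethyl-1,3-bis(trimethylsilyloxy)cyclohexa-1,3-diene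
Product: 13 3-methyl-1-{6-[2-(4-triisopropylsilyloxyphenyl)ethyl]-2,4-bis(trimethylsilyloxy)phenyl}but-2-en-1-one, via bicyclo[2.2.2]octadiene cycloadduct 12 (not isolated)
Conditions: 11 (3 equiv), neat or minimal xylenes, 150 °C, sealed tube; then volatiles removed in vacuo, crude 13 used directly
Reagents that add atoms: none
Why: A thermal, concerted but asynchronous [4+2] cycloaddition of the electron-rich diene to the electron-poor triple bond gives racemic adduct 12, whose C(CH3)2–CH2 bridge is then expelled as isobutene in a retro-Diels–Alder step driven by aromatisation (Alder–Rickert sequence, known for this diene with acyl-activated alkynes). The six-membered carbocycle that becomes the chromene benzene ring closes by intermolecular cycloaddition across the alkyne, forming C4a–C8a and C5–C6. No stereocentre survives, since the two bridgeheads of 12 become aromatic carbons. Regioselectivity rests on the diene: its unsubstituted terminus, to which both silyloxy groups donate, bonds to the β-carbon of the ynone bearing the arylethyl chain, so the silyloxy-bearing terminus ends up next to the acyl carbon. Chemoselectivity for the alkyne follows from the unhindered linear ynone against the β,β-dimethyl-substituted alkene of the enone, and the aryl triisopropylsilyl ether is inert to heat.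

Step 9
Reactants: 13 3-methyl-1-{6-[2-(4-triisopropylsilyloxyphenyl)ethyl]-2,4-bis(trimethylsilyloxy)phenyl}but-2-en-1-one
Product: 15 7-hydroxy-2,2-dimethyl-5-[2-(4-triisopropylsilyloxyphenyl)ethyl]chroman-4-one, via dihydroxyaryl enone 14 (not isolated)
Conditions: pyridinium p-toluenesulfonate (cat.), MeOH–THF, rt; then Et3N, 50 °C
Reagents that add atoms: none
Why: Aryl trimethylsilyl ethers are methanolysed under conditions that leave the hindered triisopropylsilyl ether intact, and the freed C8a phenol then closes the pyranone by a base-catalysed 6-endo-trig oxa-Michael addition to the β,β-dimethyl enone, the known cyclisation of ortho-hydroxyaryl 3-methylbut-2-enyl ketones.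

Step 10
Reactants: 15 7-hydroxy-2,2-dimethyl-5-[2-(4-triisopropylsilyloxyphenyl)ethyl]chroman-4-one; 16 1-bromo-3-methylbut-2-ene (prenyl bromide)
Product: 17 2,2-dimethyl-7-(3-methylbut-2-enyloxy)-5-[2-(4-triisopropylsilyloxyphenyl)ethyl]chroman-4-one
Conditions: 16, K2CO3, acetone, reflux
Reagents that add atoms: 1-bromo-3-methylbut-2-ene 16, CC(C)=CCBr
Why: Williamson ether synthesis on the only free phenol, which is acidic because it is para to the ketone, so O-alkylation by SN2 at the primary allylic bromide needs no selectivity.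

Step 11
Reactants: 17 2,2-dimethyl-7-(3-methylbut-2-enyloxy)-5-[2-(4-triisopropylsilyloxyphenyl)ethyl]chroman-4-one
Product: 18 racemic 2,2-dimethyl-7-(3-methylbut-2-enyloxy)-5-[2-(4-triisopropylsilyloxyphenyl)ethyl]chroman-4-ol
Conditions: NaBH4, MeOH–THF, 0 °C to rt
Reagents that add atoms: none
Why: Borohydride reduction of the aryl ketone to the benzylic alcohol; the new C4 centre is racemic and is removed in the next step.

Step 12
Reactants: 18 racemic 2,2-dimethyl-7-(3-methylbut-2-enyloxy)-5-[2-(4-triisopropylsilyloxyphenyl)ethyl]chroman-4-ol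
Product: 20 triisopropyl{4-[2-(2,2-dimethyl-7-(3-methylbut-2-enyloxy)-2H-chromen-5-yl)ethyl]phenoxy}silane, via chroman-4-yl methanesulfonate 19 (not isolated)
Conditions: MsCl, Et3N (excess), CH2Cl2, 0 °C to 40 °C
Reagents that add atoms: none
Why: Mesylation of the alkoxy-activated benzylic alcohol and base-mediated elimination give the conjugated C3–C4 alkene under non-acidic conditions, which protects the prenyl ether and avoids a long-lived C4 cation.

Step 13
Reactants: 20 triisopropyl{4-[2-(2,2-dimethyl-7-(3-methylbut-2-enyloxy)-2H-chromen-5-yl)ethyl]phenoxy}silane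
Product: 21 4-{2-[2,2-dimethyl-7-(3-methylbut-2-enyloxy)-2H-chromen-5-yl]ethyl}phenol (target CNP0337021.0)
Conditions: Bu4NF, THF, 0 °C; H2O
Reagents that add atoms: none
Why: Fluoride cleavage of the aryl silyl ether is driven by the Si–F bond and does not touch the chromene or the allylic aryl ether.

Compound list
1 | methyl 3-(4-hydroxyphenyl)propanoate | COC(=O)CCc1ccc(O)cc1 | starting material
2 | methyl 3-[4-(triisopropylsilyloxy)phenyl]propanoate | COC(=O)CCc1ccc(O[Si](C(C)C)(C(C)C)C(C)C)cc1 | intermediate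
3 | 3-[4-(triisopropylsilyloxy)phenyl]propanal | O=CCCc1ccc(O[Si](C(C)C)(C(C)C)C(C)C)cc1 | intermediate
4 | dimethyl (1-diazo-2-oxopropyl)phosphonate (Ohira–Bestmann reagent) | CC(=O)C(=[N+]=[N-])P(=O)(OC)OC | starting material
5 | [4-(but-3-yn-1-yl)phenoxy]triisopropylsilane | C#CCCc1ccc(O[Si](C(C)C)(C(C)C)C(C)C)cc1 | intermediate
6 | 3-methylbut-2-enal (prenal) | CC(C)=CC=O | starting material
7 | racemic 2-methyl-8-[4-(triisopropylsilyloxy)phenyl]oct-2-en-5-yn-4-ol | CC(C)=CC(O)C#CCCc1ccc(O[Si](C(C)C)(C(C)C)C(C)C)cc1 | intermediate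
8 | 2-methyl-8-[4-(triisopropylsilyloxy)phenyl]oct-2-en-5-yn-4-one | CC(C)=CC(=O)C#CCCc1ccc(O[Si](C(C)C)(C(C)C)C(C)C)cc1 | intermediate
9 | dimedone (5,5-dimethylcyclohexane-1,3-dione) | CC1(C)CC(=O)CC(=O)C1 | starting material
10 | 5,5-dimethyl-3-(trimethylsilyloxy)cyclohex-2-en-1-one | CC1(C)CC(=O)C=C(O[Si](C)(C)C)C1 | intermediate
11 | 5,5-dimethyl-1,3-bis(trimethylsilyloxy)cyclohexa-1,3-diene | C[Si](C)(C)OC1=CC(O[Si](C)(C)C)=CC(C)(C)C1 | intermediate
12 | racemic 1-{8,8-dimethyl-3-[2-(4-triisopropylsilyloxyphenyl)ethyl]-1,5-bis(trimethylsilyloxy)bicyclo[2.2.2]octa-2,5-dien-2-yl}-3-methylbut-2-en-1-one | CC(C)=CC(=O)C1=C(CCc2ccc(O[Si](C(C)C)(C(C)C)C(C)C)cc2)C3C(O[Si](C)(C)C)=CC1(O[Si](C)(C)C)CC3(C)C | intermediate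
13 | 3-methyl-1-{6-[2-(4-triisopropylsilyloxyphenyl)ethyl]-2,4-bis(trimethylsilyloxy)phenyl}but-2-en-1-one (bis-trimethylsilyl ether of the 4-acyl-5-arylethyl resorcinol) | CC(C)=CC(=O)c1c(CCc2ccc(O[Si](C(C)C)(C(C)C)C(C)C)cc2)cc(O[Si](C)(C)C)cc1O[Si](C)(C)C | intermediate
14 | 1-{2,4-dihydroxy-6-[2-(4-triisopropylsilyloxyphenyl)ethyl]phenyl}-3-methylbut-2-en-1-one | CC(C)=CC(=O)c1c(CCc2ccc(O[Si](C(C)C)(C(C)C)C(C)C)cc2)cc(O)cc1O | intermediate
15 | 7-hydroxy-2,2-dimethyl-5-[2-(4-triisopropylsilyloxyphenyl)ethyl]chroman-4-one | CC1(C)CC(=O)c2c(CCc3ccc(O[Si](C(C)C)(C(C)C)C(C)C)cc3)cc(O)cc2O1 | intermediate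
16 | 1-bromo-3-methylbut-2-ene (prenyl bromide) | CC(C)=CCBr | starting material
17 | 2,2-dimethyl-7-(3-methylbut-2-enyloxy)-5-[2-(4-triisopropylsilyloxyphenyl)ethyl]chroman-4-one | CC(C)=CCOc1cc(CCc2ccc(O[Si](C(C)C)(C(C)C)C(C)C)cc2)c2c(c1)OC(C)(C)CC2=O | intermediate
18 | racemic 2,2-dimethyl-7-(3-methylbut-2-enyloxy)-5-[2-(4-triisopropylsilyloxyphenyl)ethyl]chroman-4-ol | CC(C)=CCOc1cc(CCc2ccc(O[Si](C(C)C)(C(C)C)C(C)C)cc2)c2c(c1)OC(C)(C)CC2O | intermediate
19 | racemic 2,2-dimethyl-7-(3-methylbut-2-enyloxy)-5-[2-(4-triisopropylsilyloxyphenyl)ethyl]chroman-4-yl methanesulfonate | CC(C)=CCOc1cc(CCc2ccc(O[Si](C(C)C)(C(C)C)C(C)C)cc2)c2c(c1)OC(C)(C)CC2OS(C)(=O)=O | intermediate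
20 | triisopropyl{4-[2-(2,2-dimethyl-7-(3-methylbut-2-enyloxy)-2H-chromen-5-yl)ethyl]phenoxy}silane | CC(C)=CCOc1cc(CCc2ccc(O[Si](C(C)C)(C(C)C)C(C)C)cc2)c2c(c1)OC(C)(C)C=C2 | intermediate
21 | 4-{2-[2,2-dimethyl-7-(3-methylbut-2-enyloxy)-2H-chromen-5-yl]ethyl}phenol (no stereocentres, no stereodefined alkene) | CC(C)=CCOc1cc(CCc2ccc(O)cc2)c2c(c1)OC(C)(C)C=C2 | target

Total step count: 13. Longest linear sequence: 11 steps (steps 1–5 and 8–13, from compound 1); the diene branch (steps 6–7) is 2 steps.

Steps most likely to fail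

Step 8. The cycloaddition to a β-alkyl ynone may be slow at temperatures where the cross-conjugated enynone oligomerises or reacts through its enone, giving low conversion to the arene. Fallback, setting out from alkyne 5 and diene 11 and returning at chromanone 15: lithiation of 5 and acylation with N-methoxy-N-methylacetamide would give 6-[4-(triisopropylsilyloxy)phenyl]hex-3-yn-2-one F1, a simpler dienophile without the enone. Heating F1 with diene 11 would give the bicyclo[2.2.2]octadiene adduct F2 and, after loss of isobutene, the bis(trimethylsilyl) acetophenone F3. Methanolysis would give 2,4-dihydroxy-6-(arylethyl)acetophenone F4. Kabbe condensation of F4 with acetone and pyrrolidine would then build the 2,2-dimethylpyranone ring and rejoin the route at 15.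

Step 12. Ionisation at the electron-rich benzylic C4 may lead to substitution by chloride, dimerisation with the chromene formed, or attack on the prenyl ether instead of clean elimination. Fallback, setting out from ketone 17 and returning at chromene 20: condensation of 17 with p-toluenesulfonyl hydrazide would give the tosylhydrazone F5. Shapiro elimination with LiN(iPr)2 in THF and protonation of the C4 vinyllithium with water would give 20 directly, bypassing alcohol 18 and any benzylic leaving group.

Step 3. Methanolysis of the aryl silyl ether by K2CO3 in methanol may compete with the homologation and cause loss of the protecting group. Fallback, setting out from aldehyde 3 and returning at alkyne 5: Corey–Fuchs homologation under aprotic conditions. CBr4 and PPh3 in CH2Cl2 would give [4-(4,4-dibromobut-3-en-1-yl)phenoxy]triisopropylsilane F6. Treatment of F6 with n-BuLi in THF at −78 °C and a water quench would then give 5.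

Further compounds
F1 | step 8 | 6-[4-(triisopropylsilyloxy)phenyl]hex-3-yn-2-one | CC(=O)C#CCCc1ccc(O[Si](C(C)C)(C(C)C)C(C)C)cc1
F2 | step 8 | racemic 1-{8,8-dimethyl-3-[2-(4-triisopropylsilyloxyphenyl)ethyl]-1,5-bis(trimethylsilyloxy)bicyclo[2.2.2]octa-2,5-dien-2-yl}ethanone | CC(=O)C1=C(CCc2ccc(O[Si](C(C)C)(C(C)C)C(C)C)cc2)C3C(O[Si](C)(C)C)=CC1(O[Si](C)(C)C)CC3(C)C
F3 | step 8 | 1-{6-[2-(4-triisopropylsilyloxyphenyl)ethyl]-2,4-bis(trimethylsilyloxy)phenyl}ethanone | CC(=O)c1c(CCc2ccc(O[Si](C(C)C)(C(C)C)C(C)C)cc2)cc(O[Si](C)(C)C)cc1O[Si](C)(C)C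
F4 | step 8 | 1-{2,4-dihydroxy-6-[2-(4-triisopropylsilyloxyphenyl)ethyl]phenyl}ethanone | CC(=O)c1c(CCc2ccc(O[Si](C(C)C)(C(C)C)C(C)C)cc2)cc(O)cc1O
F5 | step 12 | p-toluenesulfonylhydrazone of chromanone 17 | CC(C)=CCOc1cc(CCc2ccc(O[Si](C(C)C)(C(C)C)C(C)C)cc2)c2c(c1)OC(C)(C)CC2=NNS(=O)(=O)c1ccc(C)cc1
F6 | step 3 | [4-(4,4-dibromobut-3-en-1-yl)phenoxy]triisopropylsilane | BrC(Br)=CCCc1ccc(O[Si](C(C)C)(C(C)C)C(C)C)cc1
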